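**Retrosynthetic overview**

1. Order of assembly: syringaldehyde (1) + chloroacetyl imide (2) → 3; + ethyl diazoacetate (4) → β‑keto ester 5; + phenol 6 → benzofuran 7; → cis‑8 → trans‑9; + veratraldehyde (10) → 11 → target (12).
2. Last disconnection: all three primary alcohols of 12 come from one global hydride reduction of 11 (imide, ethyl ester, methyl ester).
3. 8‑O‑4′ unit: the C7–C8 bond is made by an auxiliary‑controlled anti‑aldol of the aryloxyacetyl imide with 10, setting C7 (S) and C8 (R).
4. Dihydrobenzofuran: C2 is set by enantioselective dearomative hydrogenation of the fully aromatic benzofuran 7 (key step); C3 is then epimerised to trans.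
5. Ring formation: only the furan ring is built (C3a–C3 and O1–C2 in one oxidative annulation of 6 with 5); all benzene rings are purchased.

Assumptions: (i) one calibration run settles which commercial antipode of the NHC ligand gives the 2R face in Step 4, and the (R)‑auxiliary gives the (2S,3S) anti‑aldol in Step 5 by the chelated‑enolate model; if the aldol sense is reversed, the other commercial antipode of the auxiliary is used. (ii) Compounds 2 and 6 are taken as purchasable (each is otherwise one routine step from (R)‑4‑benzyloxazolidin‑2‑one or ferulic acid).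

**Route**

Step 1
Reactants: 1 syringaldehyde; 2 (R)‑4‑benzyl‑3‑(chloroacetyl)oxazolidin‑2‑one
Product: 3 (R)‑4‑benzyl‑3‑[2‑(4‑formyl‑2,6‑dimethoxyphenoxy)acetyl]oxazolidin‑2‑one
Conditions: K2CO3, NaI (cat.), MeCN, 45 °C
Reagents that add atoms: compound 2, O=C(CCl)N1[C@H](Cc2ccccc2)COC1=O
Why: Williamson etherification (SN2, Finkelstein‑assisted) of the weakly basic 4‑formylphenoxide on the α‑chloro imide, which installs the aldol donor without a separate protecting group.

Step 2
Reactants: 3; 4 ethyl diazoacetate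
Product: 5 ethyl 3‑{4‑[2‑((R)‑4‑benzyl‑2‑oxooxazolidin‑3‑yl)‑2‑oxoethoxy]‑3,5‑dimethoxyphenyl}‑3‑oxopropanoate
Conditions: NbCl5 (5 mol %), CH2Cl2, rt
Reagents that add atoms: ethyl diazoacetate, CCOC(=O)C=[N+]=[N-] (N2 is lost)
Why: Roskamp homologation (Lewis‑acid addition of the diazoester to ArCHO, then 1,2‑H shift with loss of N2) gives the β‑keto ester directly, and the imide is inert to these conditions.

Step 3
Reactants: 5; 6 methyl 3‑(4‑hydroxy‑3‑methoxyphenyl)propanoate (2–3 equiv)
Product: 7 ethyl 2‑{4‑[2‑((R)‑4‑benzyl‑2‑oxooxazolidin‑3‑yl)‑2‑oxoethoxy]‑3,5‑dimethoxyphenyl}‑7‑methoxy‑5‑(3‑methoxy‑3‑oxopropyl)benzofuran‑3‑carboxylate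
Conditions: FeCl3·6H2O (10 mol %), (t‑BuO)2 (2 equiv), DCE, 100 °C
Reagents that add atoms: compound 6, COC(=O)CCc1ccc(O)c(OC)c1
Why: Iron‑catalysed cross‑dehydrogenative coupling of the only free ortho C–H of phenol 6 with the keto‑ester α‑carbon, followed by cyclodehydration of the phenol OH onto the aryl ketone (tandem oxidative coupling–annulation), gives the 2‑aryl‑3‑carboxylate benzofuran with the 7‑OMe/5‑alkyl pattern.

Step 4 (key step, one pot)
Reactants: 7
Product: 9 trans‑(2R,3R) ethyl 2‑aryl‑7‑methoxy‑5‑(3‑methoxy‑3‑oxopropyl)‑2,3‑dihydrobenzofuran‑3‑carboxylate (aryl as in 7), formed via the cis‑(2R,3S) isomer 8, which is not isolated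
Conditions: [Ru(cod)(2‑methylallyl)2] (10 mol %), SINpEt·HBF4 (antipode giving the 2R product), KOt‑Bu (catalyst preformed), H2 (100 bar), toluene, 40 °C; then vent, DBU, 60 °C
Reagents that add atoms: none (H2 only)
Why: Proposed new method: enantioselective dearomative hydrogenation of a 2‑aryl‑benzofuran‑3‑carboxylate, where the closest known reaction is Ru–bis(NHC) asymmetric hydrogenation of 2‑arylbenzofurans to 2‑aryl‑2,3‑dihydrobenzofurans; the ester‑polarised C2=C3 bond is the least aromatic π‑bond, so Ru–H syn‑addition occurs there with the chiral NHC pocket choosing the face (C2 = R, cis‑8), and DBU then epimerises only the ester α‑carbon C3 to the thermodynamically favoured trans isomer 9 without touching C2 (the cis→trans ester epimerisation is known chemistry).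

Step 5
Reactants: 9; 10 veratraldehyde (1.3 equiv)
Product: 11 the (2S,3S) anti‑aldol adduct as its TMS ether: imide 9 carrying on the aryloxy‑bearing α‑carbon a (S)‑CH(OSiMe3)(3,4‑dimethoxyphenyl) group
Conditions: MgCl2 (20 mol %), Et3N (2 equiv), TMSCl (1.5 equiv), EtOAc, rt
Reagents that add atoms: veratraldehyde, COc1ccc(C=O)cc1OC; TMSCl, C[Si](C)(C)Cl
Why: Evans MgCl2‑catalysed anti‑aldol: soft enolisation gives the Mg‑chelated (Z)‑enolate of the imide only (the esters are not enolised), the non‑enolisable aryl aldehyde adds anti to the auxiliary benzyl group through a boat transition state to set C8 and C7 as the anti (erythro) pair, and O‑silylation makes the addition irreversible.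

Step 6
Reactants: 11
Product: 12 (1S,2R)‑1‑(3,4‑dimethoxyphenyl)‑2‑{4‑[(2R,3S)‑3‑(hydroxymethyl)‑5‑(3‑hydroxypropyl)‑7‑methoxy‑2,3‑dihydrobenzofuran‑2‑yl]‑2,6‑dimethoxyphenoxy}propane‑1,3‑diol
Conditions: LiBH4 (excess), MeOH, THF, 0 → 40 °C; then K2CO3, MeOH, rt
Reagents that add atoms: none
Why: Global hydride reduction: LiBH4 reductively cleaves the N‑acyl oxazolidinone and reduces both esters to the three primary alcohols without epimerising C8 or C3 (the TMS ether blocks retro‑aldol), and mild methanolysis then frees the benzylic alcohol without acid.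

**Compound list**

1 | syringaldehyde | COc1cc(C=O)cc(OC)c1O | starting material
2 | (R)‑4‑benzyl‑3‑(chloroacetyl)oxazolidin‑2‑one | O=C(CCl)N1[C@H](Cc2ccccc2)COC1=O | starting material
3 | (R)‑4‑benzyl‑3‑[2‑(4‑formyl‑2,6‑dimethoxyphenoxy)acetyl]oxazolidin‑2‑one | O=Cc1cc(OC)c(OCC(=O)N2[C@H](Cc3ccccc3)COC2=O)c(OC)c1 | intermediate
4 | ethyl diazoacetate | CCOC(=O)C=[N+]=[N-] | starting material
5 | aryl β‑keto ester | CCOC(=O)CC(=O)c1cc(OC)c(OCC(=O)N2[C@H](Cc3ccccc3)COC2=O)c(OC)c1 | intermediate
6 | methyl 3‑(4‑hydroxy‑3‑methoxyphenyl)propanoate | COC(=O)CCc1ccc(O)c(OC)c1 | starting material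
7 | 2‑aryl‑benzofuran‑3‑carboxylate | CCOC(=O)c1c(-c2cc(OC)c(OCC(=O)N3[C@H](Cc4ccccc4)COC3=O)c(OC)c2)oc2c(OC)cc(CCC(=O)OC)cc12 | intermediate
8 | cis‑(2R,3S)‑dihydrobenzofuran ester (not isolated) | O=C(COc1c(OC)cc([C@@H]2Oc3c(OC)cc(CCC(=O)OC)cc3[C@@H]2C(=O)OCC)cc1OC)N1[C@H](Cc2ccccc2)COC1=O | intermediate
9 | trans‑(2R,3R)‑dihydrobenzofuran ester | O=C(COc1c(OC)cc([C@@H]2Oc3c(OC)cc(CCC(=O)OC)cc3[C@H]2C(=O)OCC)cc1OC)N1[C@H](Cc2ccccc2)COC1=O | intermediate
10 | veratraldehyde | COc1ccc(C=O)cc1OC | starting material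
11 | (2S,3S) anti‑aldol adduct, TMS ether | COc1ccc([C@H](O[Si](C)(C)C)[C@@H](C(=O)N2[C@H](Cc3ccccc3)COC2=O)Oc2c(OC)cc([C@@H]3Oc4c(OC)cc(CCC(=O)OC)cc4[C@H]3C(=O)OCC)cc2OC)cc1OC | intermediate
12 | (1S,2R)‑1‑(3,4‑dimethoxyphenyl)‑2‑{4‑[(2R,3S)‑3‑(hydroxymethyl)‑5‑(3‑hydroxypropyl)‑7‑methoxy‑2,3‑dihydrobenzofuran‑2‑yl]‑2,6‑dimethoxyphenoxy}propane‑1,3‑diol | COc1ccc([C@H](O)[C@@H](CO)Oc2c(OC)cc([C@@H]3Oc4c(OC)cc(CCCO)cc4[C@H]3CO)cc2OC)cc1OC | target

**Totals**

Total steps: 6 (Step 4 is a one‑pot hydrogenation/epimerisation). Longest linear sequence: 6 (1 → 3 → 5 → 7 → 9 → 11 → 12).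

**Three steps most likely to fail, with fallbacks**

- **Step 4** (reactivity and ee on a tetrasubstituted, ester‑bearing benzofuran). Fallback: abandon the dearomatisation and build the dihydrofuran by Rh2(S‑PTTL)4‑catalysed intramolecular benzylic C–H insertion of an aryldiazoacetate (2‑(syringyl‑CH2O)aryl diazoacetate derived from 6), giving the cis ester, followed by the same C3 epimerisation.
- **Step 3** (phenol homocoupling or low conversion with a guaiacol‑type phenol and a functionalised keto ester). Fallback: ortho‑iodinate 6, Sonogashira‑couple it with the aryl alkyne made from 3 (Ohira–Bestmann), then close the ring by PdI2/KI oxidative alkoxycarbonylative cyclisation (CO/air, EtOH) to the same 3‑carboxylate.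
- **Step 5** (anti selectivity and facial sense are not established for an α‑aryloxyacetyl imide). Fallback: carry the syringyl oxygen as a benzyl ether instead of the imide, unmask it after Step 4, alkylate with ethyl 2‑bromo‑3‑(3,4‑dimethoxyphenyl)‑3‑oxopropanoate, and set C7/C8 by a ketoreductase dynamic kinetic reduction of the α‑aryloxy‑β‑keto ester (enzyme panel screened for the anti (2S,3S) isomer) before the global reduction.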